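If you ask the west run for the flask's orders in catalyst and reagent, it gives no direct reading, because it holds catalyst at 20 mM and reagent at 2.2 M, the flask's own charges, and varies neither.

| setting | west | flask |
|---|---|---|
| substrate | 1 M | 2.0 M |
| reagent | 2.2 M | 2.20 M |
| catalyst | 20 mM | 20 mM |
| remark | run made earlier |  |

- west (time / d: product / %): 0.250: 11; 0.625: 25; 1.67: 41; 4.00: 55

(readings scatter by 1.5 percentage points)

* apparent order in catalyst when 5.0% of the substrate are converted (percent change of the rate of making product for one percent more catalyst charged)
* apparent order in reagent when 5.0% of the substrate are converted (percent change of the rate of making product for one percent more reagent charged)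

- what was read earlier has a scatter of 1.5 percentage points, one standard deviation
- no earlier run changes the charge of catalyst; that part of a forecast is a guess
- no earlier run changes the charge of reagent; that part of a forecast is a guess

What the west run does show is slowing: its mean rate falls from 0.440 /d of the charged substrate up to the first reading to 0.0601 /d over the last span. You might blame a shortage of reagent, but if one reagent goes into each product, the last west reading has used 25.0% of its charge, less than half of it, which is too little to explain the slowing. My first estimate for the reagent is order 1, on the guess that it enters the step that makes product; you can object that it might enter after that step, and no run answers this, so the 1 stays a guess.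

For the catalyst the first estimate is also order 1. The objection is that two catalysts may pair into a resting dimer, a resting state, in fast equilibrium, and then the rate follows the free catalyst rather than the charge:

charged catalyst = [catalyst] + 2K[catalyst][catalyst]

apparent order in catalyst = 1/(1 + d), where d is the share of the charge paired

Here K is the equilibrium constant of the pairing, and with substrate and reagent held fixed and the rate proportional to free catalyst, the order runs from 1 with nothing paired down to 0.500 with the charge fully paired. The west run doesn't give d, so I guess a share of 0.5 and commit to the paired-catalyst order 0.667.

The forecast says 0.9 for catalyst, between 0.5 and 1.1, and 0.5 for reagent, between 0 and 1.05, holding the first near one, “perhaps lowered by dimeric or off-cycle resting states”. My catalyst order is lower than the forecast's, and my reagent order is higher.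

The flask gives 0.66 for catalyst and 1.0 for reagent.

    2 catalyst ⇌ resting dimer, settled at all times (K = 47.0 /M)
    substrate + reagent + catalyst → catalyst + product (k = 2.70 × 10⁻⁴ /M²/s)
    2 substrate → homo dimer (k = 3.30 × 10⁻⁶ /M/s)

In the flask 49.0% of the catalyst is resting dimer at 0.0314 d, and the rule with that share gives 0.671, where my guessed share gave 0.667 and the flask gives 0.66. At 0.786 d the flask's product step uses substrate at 0.91 of the rate of the homo dimer step, and of their turnover up to 6.00 d the homo dimer step has half behind it by 0.364 d, earlier than the product step at 0.786 d. At 6.00 d the flask holds 45.7% of the substrate charged as product against 51.0% as homo dimer, each homo dimer holding two substrate.

The data are calculated for an exercise; scatter was added.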